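**Plan**
- Retrosynthetic cuts, in order: the five silicon-based O-protecting groups; the C2=C3 double bond (back to a C2–C3 single bond); the C3–C4 bond, between a 1-(pyridin-3-yl)cyclopropanol N-oxide and an (E,E)-dienyl iodide; the cyclopropanol C1–pyridine C3 bond; the pyridine C5–C1′ bond; the two pyridine C–O bonds.
- Enabling feature: the ketone carbon C1 and the chain carbons C2 and C3 are carried as a cyclopropanol ring on pyridine C3. Strain release by C1–C3 cleavage makes C3, normally the electrophilic β-carbon, a palladium homoenolate nucleophile that joins C4 of the dienyl iodide.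
- Forward order: the pyridine and cyclohexane rings are bought intact and joined at C5; the cyclopropane is added at C3; N-oxidation follows. The C4–C10 chain is built separately, joined at C3–C4, dehydrogenated at C2–C3, and all silicon groups are removed at the end.
- Stereochemistry: C8 (R) from a copper-catalysed asymmetric SN2′ ethylation; the cis-1,4-diol from equatorial attack of the C5 aryllithium on 4-silyloxycyclohexanone; the E-alkenes from cross-metathesis, Takai olefination, retention in the coupling and syn-elimination.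

Key step: step 10

Numbering used: chain C1 (ketone carbon) to C10; cyclohexane C1′ (carbinol on the pyridine) to C4′; "cis" refers to the two oxygen substituents on C1′ and C4′.
Assumption: (S,S)-Taniaphos is taken to deliver the R configuration at C8 in step 7; if the sense of induction is the opposite, the (R,R) ligand is used with no other change.

**Step 1**
Reactants: 1 5-bromo-2,4-dichloropyridine
Product: 2 5-bromo-2,4-bis[2-(trimethylsilyl)ethoxy]pyridine
Conditions: 2-(trimethylsilyl)ethanol (2.5 equiv), NaH, THF–DMF, 0 → 70 °C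
Reagents that add atoms: 2-(trimethylsilyl)ethanol, C[Si](C)(C)CCO
Why: Twofold nucleophilic aromatic substitution (SNAr) by the sodium alkoxide at C4 and then C2, both activated by the ring nitrogen, while the unactivated C5 bromide should remain as the handle for step 2.

**Step 2**
Reactants: 2 5-bromo-2,4-bis[2-(trimethylsilyl)ethoxy]pyridine + 3 4-(tert-butyldimethylsilyloxy)cyclohexan-1-one
Product: 6 5-[cis-4-(tert-butyldimethylsilyloxy)-1-(triethylsilyloxy)cyclohexyl]-2,4-bis[2-(trimethylsilyl)ethoxy]pyridine, via 5-lithiopyridine 4 (not isolated), via lithium alkoxide 5 (not isolated)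
Conditions: n-BuLi, THF, −78 °C; 3; then Et3SiOTf, −78 → 0 °C
Reagents that add atoms: triethylsilyl trifluoromethanesulfonate, CC[Si](CC)(CC)OS(=O)(=O)C(F)(F)F
Why: Bromine–lithium exchange, 1,2-addition of the aryllithium to the ketone and in situ silylation of the tertiary alkoxide; the ortho-alkoxy aryllithium should attack the chair with the equatorial silyloxy group from the equatorial direction, which places the pyridyl group equatorial and the new C1′ oxygen axial and thus cis to the C4′ oxygen, and the minor trans isomer would be removed by chromatography.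

**Step 3**
Reactants: 6 5-[cis-4-(tert-butyldimethylsilyloxy)-1-(triethylsilyloxy)cyclohexyl]-2,4-bis[2-(trimethylsilyl)ethoxy]pyridine + 7 1-ethoxycyclopropan-1-ol (cyclopropanone ethyl hemiacetal)
Product: 10 1-{5-[cis-4-(tert-butyldimethylsilyloxy)-1-(triethylsilyloxy)cyclohexyl]-2,4-bis[2-(trimethylsilyl)ethoxy]pyridin-3-yl}cyclopropan-1-ol, via 3-lithiopyridine 8 (not isolated), via pyridylmagnesium bromide 9 (not isolated)
Conditions: s-BuLi, TMEDA, THF, −78 °C; MgBr2·OEt2; then 7 premixed with MeMgBr (1 equiv), THF, 0 °C → rt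
Reagents that add atoms: none
Why: Directed ortho-metalation at C3, the only ring position flanked by two alkoxy groups, then transmetalation to magnesium and 1,2-addition to cyclopropanone released from the bromomagnesium salt of its hemiacetal (the hemiacetal route to 1-substituted cyclopropanols), which installs C1, C2 and C3 of the acyl chain as a strained ring.

**Step 4**
Reactants: 10 1-{5-[cis-4-(tert-butyldimethylsilyloxy)-1-(triethylsilyloxy)cyclohexyl]-2,4-bis[2-(trimethylsilyl)ethoxy]pyridin-3-yl}cyclopropan-1-ol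
Product: 11 5-[cis-4-(tert-butyldimethylsilyloxy)-1-(triethylsilyloxy)cyclohexyl]-3-(1-hydroxycyclopropyl)-2,4-bis[2-(trimethylsilyl)ethoxy]pyridine 1-oxide
Conditions: mCPBA, CH2Cl2, 0 °C → rt
Reagents that add atoms: 3-chloroperoxybenzoic acid (mCPBA), OOC(=O)c1cccc(Cl)c1
Why: Peracid N-oxidation of the pyridine, whose nitrogen is made nucleophilic by the 4-alkoxy group and should be the most readily oxidised site at 0 °C, sets the N–O bond before any alkene is present.

**Step 5**
Reactants: 12 methyl (E)-4-bromobut-2-enoate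
Product: 13 (E)-4-bromobut-2-en-1-ol
Conditions: i-Bu2AlH (2.2 equiv), CH2Cl2, −78 °C
Reagents that add atoms: none
Why: 1,2-Reduction of the conjugated ester to the allylic alcohol with i-Bu2AlH at low temperature, which should leave the allylic bromide and the E double bond untouched.

**Step 6**
Reactants: 13 (E)-4-bromobut-2-en-1-ol
Product: 14 (E)-(4-bromobut-2-enyloxy)(tert-butyl)dimethylsilane
Conditions: t-BuMe2SiOTf, 2,6-lutidine, CH2Cl2, −78 °C
Reagents that add atoms: tert-butyldimethylsilyl trifluoromethanesulfonate, CC(C)(C)[Si](C)(C)OS(=O)(=O)C(F)(F)F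
Why: O-Silylation with a silyl triflate and a hindered pyridine base, chosen because a nucleophilic base would be alkylated by the allylic bromide.

**Step 7**
Reactants: 14 (E)-(4-bromobut-2-enyloxy)(tert-butyl)dimethylsilane
Product: 15 (R)-tert-butyl[(2-ethylbut-3-en-1-yl)oxy]dimethylsilane
Conditions: EtMgBr, CuBr·SMe2 (1 mol %), (S,S)-Taniaphos (1.2 mol %), CH2Cl2, −75 °C
Reagents that add atoms: ethylmagnesium bromide, CC[Mg]Br
Why: Copper-catalysed asymmetric allylic alkylation (SN2′) with a Grignard reagent, in which the Taniaphos-bound alkylcopper species should deliver ethyl to one enantioface of the alkene carbon next to the CH2OSi group, setting C8 as R and giving the branched terminal alkene.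

**Step 8**
Reactants: 15 (R)-tert-butyl[(2-ethylbut-3-en-1-yl)oxy]dimethylsilane
Product: 16 (R,E)-4-[(tert-butyldimethylsilyloxy)methyl]hex-2-enal
Conditions: crotonaldehyde (5 equiv), second-generation Hoveyda–Grubbs catalyst (5 mol %), CH2Cl2, 40 °C
Reagents that add atoms: (E)-but-2-enal (crotonaldehyde), C/C=C/C=O
Why: Olefin cross-metathesis of the monosubstituted alkene with an excess of crotonaldehyde, which should be E-selective for the conjugated enal and runs under neutral conditions that do not touch the allylic stereocentre.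

**Step 9**
Reactants: 16 (R,E)-4-[(tert-butyldimethylsilyloxy)methyl]hex-2-enal
Product: 17 tert-butyl{[(2R,3E,5E)-2-ethyl-6-iodohexa-3,5-dien-1-yl]oxy}dimethylsilane
Conditions: CHI3, CrCl2, THF–1,4-dioxane, 0 °C → rt
Reagents that add atoms: iodoform, IC(I)I
Why: Takai olefination, in which the geminal dichromium species from CHI3 and CrCl2 adds to the aldehyde and eliminates to the E-vinyl iodide under non-basic conditions, so that the E,E-dienyl iodide should form with C8 intact.

**Step 10**
Reactants: 11 5-[cis-4-(tert-butyldimethylsilyloxy)-1-(triethylsilyloxy)cyclohexyl]-3-(1-hydroxycyclopropyl)-2,4-bis[2-(trimethylsilyl)ethoxy]pyridine 1-oxide + 17 tert-butyl{[(2R,3E,5E)-2-ethyl-6-iodohexa-3,5-dien-1-yl]oxy}dimethylsilane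
Product: 18 (4E,6E,8R)-8-[(tert-butyldimethylsilyloxy)methyl]-1-{5-[cis-4-(tert-butyldimethylsilyloxy)-1-(triethylsilyloxy)cyclohexyl]-1-oxido-2,4-bis[2-(trimethylsilyl)ethoxy]pyridin-1-ium-3-yl}deca-4,6-dien-1-one
Conditions: Pd(OAc)2 (5 mol %), XPhos (10 mol %), Cs2CO3, toluene, 50 °C
Reagents that add atoms: none
Why: Dienyl iodide 17 adds oxidatively to zerovalent palladium with retention of the E,E geometry, the caesium alkoxide of 11 displaces iodide on palladium, and β-carbon elimination opens the cyclopropane at the C1–C3 bond (strain release) to a palladium homoenolate bound through C3; C(sp3)–C(sp2) reductive elimination then forms the C3–C4 bond and returns zerovalent palladium. The closest known reaction type is the palladium-catalysed ring-opening cross-coupling of tertiary cyclopropanols, as ketone homoenolate equivalents, with aryl and alkenyl halides. No ring is closed (the three-membered ring is opened) and no stereocentre is formed; C8 and the cyclohexane centres are remote and untouched. The step needs reductive elimination to be faster than β-hydride elimination of the alkylpalladium, which the bulky electron-rich biarylphosphine should secure, and it needs ring opening to occur only on palladium, which the weak heterogeneous carbonate base in toluene should secure. In the substrate the cyclopropanol is the only free hydroxyl, its two CH2 groups are equivalent so that either C1–CH2 cleavage gives the same homoenolate, and the other tertiary carbinol is unstrained and silylated.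

**Step 11**
Reactants: 18 (4E,6E,8R)-8-[(tert-butyldimethylsilyloxy)methyl]-1-{5-[cis-4-(tert-butyldimethylsilyloxy)-1-(triethylsilyloxy)cyclohexyl]-1-oxido-2,4-bis[2-(trimethylsilyl)ethoxy]pyridin-1-ium-3-yl}deca-4,6-dien-1-one
Product: 21 (2E,4E,6E,8R)-8-[(tert-butyldimethylsilyloxy)methyl]-1-{5-[cis-4-(tert-butyldimethylsilyloxy)-1-(triethylsilyloxy)cyclohexyl]-1-oxido-2,4-bis[2-(trimethylsilyl)ethoxy]pyridin-1-ium-3-yl}deca-2,4,6-trien-1-one, via lithium enolate 19 (not isolated), via C2 sulfilimine 20 (not isolated)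
Conditions: LiN(SiMe3)2, THF, −78 °C; then N-tert-butylbenzenesulfinimidoyl chloride, −78 °C
Reagents that add atoms: none
Why: Mukaiyama dehydrogenation, in which the lithium enolate (C2 is the only enolisable position) is sulfenylated at C2 and the α-sulfilimine undergoes syn-elimination at low temperature toward the allylic C3 hydrogens, which should give the E-enone in conjugation with the diene without an oxidant that could attack the triene.

**Step 12**
Reactants: 21 (2E,4E,6E,8R)-8-[(tert-butyldimethylsilyloxy)methyl]-1-{5-[cis-4-(tert-butyldimethylsilyloxy)-1-(triethylsilyloxy)cyclohexyl]-1-oxido-2,4-bis[2-(trimethylsilyl)ethoxy]pyridin-1-ium-3-yl}deca-2,4,6-trien-1-one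
Product: 22 (2E,4E,6E,8R)-1-[5-(cis-1,4-dihydroxycyclohexyl)-1,4-dihydroxy-2-oxo-1,2-dihydropyridin-3-yl]-8-(hydroxymethyl)deca-2,4,6-trien-1-one
Conditions: Bu4NF, AcOH, THF, 0 → 40 °C
Reagents that add atoms: none
Why: Fluoride-induced global desilylation, in which Si–O cleavage of the three silyl ethers and β-elimination of the two 2-(trimethylsilyl)ethyl groups (loss of ethene) release the 4-hydroxyl and convert the 2-alkoxypyridine N-oxide into its 1-hydroxy-2-pyridone tautomer, while the acetic acid buffer limits base-induced isomerisation at C8 and no strong acid is present that could ionise the tertiary carbinol.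

**Compound list**
1 | 5-bromo-2,4-dichloropyridine | Clc1cc(Cl)c(Br)cn1 | starting material
2 | 5-bromo-2,4-bis[2-(trimethylsilyl)ethoxy]pyridine | C[Si](C)(C)CCOc1cc(OCC[Si](C)(C)C)c(Br)cn1 | intermediate
3 | 4-(tert-butyldimethylsilyloxy)cyclohexan-1-one | CC(C)(C)[Si](C)(C)OC1CCC(=O)CC1 | starting material
4 | 5-lithio-2,4-bis[2-(trimethylsilyl)ethoxy]pyridine | C[Si](C)(C)CCOc1cc(OCC[Si](C)(C)C)c([Li])cn1 | intermediate (not isolated)
5 | lithium cis-1-{4,6-bis[2-(trimethylsilyl)ethoxy]pyridin-3-yl}-4-(tert-butyldimethylsilyloxy)cyclohexan-1-olate | C[Si](C)(C)CCOc1cc(OCC[Si](C)(C)C)c(cn1)[C@]2(O[Li])CC[C@@H](O[Si](C)(C)C(C)(C)C)CC2 | intermediate (not isolated)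
6 | 5-[cis-4-(tert-butyldimethylsilyloxy)-1-(triethylsilyloxy)cyclohexyl]-2,4-bis[2-(trimethylsilyl)ethoxy]pyridine | C[Si](C)(C)CCOc1cc(OCC[Si](C)(C)C)c(cn1)[C@]2(O[Si](CC)(CC)CC)CC[C@@H](O[Si](C)(C)C(C)(C)C)CC2 | intermediate
7 | 1-ethoxycyclopropan-1-ol | CCOC1(O)CC1 | starting material
8 | 3-lithio derivative of 6 | C[Si](C)(C)CCOc1c([Li])c(OCC[Si](C)(C)C)c(cn1)[C@]2(O[Si](CC)(CC)CC)CC[C@@H](O[Si](C)(C)C(C)(C)C)CC2 | intermediate (not isolated)
9 | 3-(bromomagnesio) derivative of 6 | C[Si](C)(C)CCOc1c([Mg]Br)c(OCC[Si](C)(C)C)c(cn1)[C@]2(O[Si](CC)(CC)CC)CC[C@@H](O[Si](C)(C)C(C)(C)C)CC2 | intermediate (not isolated)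
10 | 1-{5-[cis-4-(tert-butyldimethylsilyloxy)-1-(triethylsilyloxy)cyclohexyl]-2,4-bis[2-(trimethylsilyl)ethoxy]pyridin-3-yl}cyclopropan-1-ol | C[Si](C)(C)CCOc1c(C3(O)CC3)c(OCC[Si](C)(C)C)c(cn1)[C@]2(O[Si](CC)(CC)CC)CC[C@@H](O[Si](C)(C)C(C)(C)C)CC2 | intermediate
11 | 5-[cis-4-(tert-butyldimethylsilyloxy)-1-(triethylsilyloxy)cyclohexyl]-3-(1-hydroxycyclopropyl)-2,4-bis[2-(trimethylsilyl)ethoxy]pyridine 1-oxide | C[Si](C)(C)CCOc1c(C3(O)CC3)c(OCC[Si](C)(C)C)c(c[n+]1[O-])[C@]2(O[Si](CC)(CC)CC)CC[C@@H](O[Si](C)(C)C(C)(C)C)CC2 | intermediate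
12 | methyl (E)-4-bromobut-2-enoate | COC(=O)/C=C/CBr | starting material
13 | (E)-4-bromobut-2-en-1-ol | OC/C=C/CBr | intermediate
14 | (E)-(4-bromobut-2-enyloxy)(tert-butyl)dimethylsilane | CC(C)(C)[Si](C)(C)OC/C=C/CBr | intermediate
15 | (R)-tert-butyl[(2-ethylbut-3-en-1-yl)oxy]dimethylsilane | CC[C@H](C=C)CO[Si](C)(C)C(C)(C)C | intermediate
16 | (R,E)-4-[(tert-butyldimethylsilyloxy)methyl]hex-2-enal | CC[C@H](/C=C/C=O)CO[Si](C)(C)C(C)(C)C | intermediate
17 | tert-butyl{[(2R,3E,5E)-2-ethyl-6-iodohexa-3,5-dien-1-yl]oxy}dimethylsilane | CC[C@H](/C=C/C=C/I)CO[Si](C)(C)C(C)(C)C | intermediate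
18 | (4E,6E,8R)-8-[(tert-butyldimethylsilyloxy)methyl]-1-{5-[cis-4-(tert-butyldimethylsilyloxy)-1-(triethylsilyloxy)cyclohexyl]-1-oxido-2,4-bis[2-(trimethylsilyl)ethoxy]pyridin-1-ium-3-yl}deca-4,6-dien-1-one | CC[C@H](/C=C/C=C/CCC(=O)c1c(OCC[Si](C)(C)C)[n+]([O-])cc(c1OCC[Si](C)(C)C)[C@]2(O[Si](CC)(CC)CC)CC[C@@H](O[Si](C)(C)C(C)(C)C)CC2)CO[Si](C)(C)C(C)(C)C | intermediate
19 | lithium C1–C2 enolate of 18 | CC[C@H](/C=C/C=C/CC=C(O[Li])c1c(OCC[Si](C)(C)C)[n+]([O-])cc(c1OCC[Si](C)(C)C)[C@]2(O[Si](CC)(CC)CC)CC[C@@H](O[Si](C)(C)C(C)(C)C)CC2)CO[Si](C)(C)C(C)(C)C | intermediate (not isolated)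
20 | 2-(N-tert-butyl-S-phenylsulfinimidoyl) derivative of 18 | CC[C@H](/C=C/C=C/CC(C(=O)c1c(OCC[Si](C)(C)C)[n+]([O-])cc(c1OCC[Si](C)(C)C)[C@]2(O[Si](CC)(CC)CC)CC[C@@H](O[Si](C)(C)C(C)(C)C)CC2)S(=NC(C)(C)C)c3ccccc3)CO[Si](C)(C)C(C)(C)C | intermediate (not isolated)
21 | (2E,4E,6E,8R)-8-[(tert-butyldimethylsilyloxy)methyl]-1-{5-[cis-4-(tert-butyldimethylsilyloxy)-1-(triethylsilyloxy)cyclohexyl]-1-oxido-2,4-bis[2-(trimethylsilyl)ethoxy]pyridin-1-ium-3-yl}deca-2,4,6-trien-1-one | CC[C@H](/C=C/C=C/C=C/C(=O)c1c(OCC[Si](C)(C)C)[n+]([O-])cc(c1OCC[Si](C)(C)C)[C@]2(O[Si](CC)(CC)CC)CC[C@@H](O[Si](C)(C)C(C)(C)C)CC2)CO[Si](C)(C)C(C)(C)C | intermediate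
22 | (2E,4E,6E,8R)-1-[5-(cis-1,4-dihydroxycyclohexyl)-1,4-dihydroxy-2-oxo-1,2-dihydropyridin-3-yl]-8-(hydroxymethyl)deca-2,4,6-trien-1-one | CC[C@H](/C=C/C=C/C=C/C(=O)c1c(O)c([C@]2(O)CC[C@@H](O)CC2)cn(O)c1=O)CO | target

**Count**
Total steps: 12. Longest linear sequence: 8 steps (steps 5 to 12); the pyridine branch is 7 steps (steps 1 to 4, then 10 to 12).

**Steps most likely to fail**

1. Step 10. The alkylpalladium homoenolate may undergo β-hydride elimination before reductive elimination, or the base may open the cyclopropanol to the ethyl ketone. The fallback sets out from 11 and comes back at 21. The ring opening is run on purpose as an oxidation with Pd(OAc)2, pyridine and O2 in toluene, so that divalent palladium opens the ring and β-hydride elimination gives the aryl vinyl ketone F1. A Heck reaction of F1 with iodide 17 (Pd(OAc)2, K2CO3, Bu4NCl, DMF) then forms the same C3–C4 bond with normal polarity and gives trienone 21 directly, so that step 11 is not needed.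

2. Step 4. The peracid may transfer oxygen to the electron-rich cyclopropanol, or the acid formed may open it, while N-oxidation of the 2-alkoxypyridine is slow. The fallback sets out from 6 and comes back at 11, with the order of oxidation and ring attachment inverted. Lithiation of 6 at C3 as in step 3 and a quench with I2 gives the 3-iodopyridine F2. mCPBA then gives the iodopyridine N-oxide F3 with no cyclopropane present. Iodine–magnesium exchange with i-PrMgCl·LiCl at −40 °C gives the pyridylmagnesium chloride F4, which is added to cyclopropanone released from 7 and MeMgBr to give 11.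

3. Step 2. Facial selectivity may be poor, because the chair with an axial silyloxy group is also populated and leads to the trans-diol series. The fallback sets out from 2 and comes back at 6, with the C4′ centre set by reduction. The aryllithium 4 is added to 1,4-dioxaspiro[4.5]decan-8-one to give the ketal alcohol F5. Aqueous HCl in THF gives the hydroxy ketone F6. NaBH4 in MeOH at low temperature delivers hydride axially to the chair with the pyridyl group equatorial and gives the cis-diol F7. t-BuMe2SiCl with imidazole silylates the secondary hydroxyl only to give the mono-silyl ether F8, and Et3SiOTf with 2,6-lutidine then gives 6.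

**Further compounds**
F1 | step 10 | 1-{5-[cis-4-(tert-butyldimethylsilyloxy)-1-(triethylsilyloxy)cyclohexyl]-1-oxido-2,4-bis[2-(trimethylsilyl)ethoxy]pyridin-1-ium-3-yl}prop-2-en-1-one | C=CC(=O)c1c(OCC[Si](C)(C)C)[n+]([O-])cc(c1OCC[Si](C)(C)C)[C@]2(O[Si](CC)(CC)CC)CC[C@@H](O[Si](C)(C)C(C)(C)C)CC2
F2 | step 4 | 5-[cis-4-(tert-butyldimethylsilyloxy)-1-(triethylsilyloxy)cyclohexyl]-3-iodo-2,4-bis[2-(trimethylsilyl)ethoxy]pyridine | C[Si](C)(C)CCOc1c(I)c(OCC[Si](C)(C)C)c(cn1)[C@]2(O[Si](CC)(CC)CC)CC[C@@H](O[Si](C)(C)C(C)(C)C)CC2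
F3 | step 4 | 5-[cis-4-(tert-butyldimethylsilyloxy)-1-(triethylsilyloxy)cyclohexyl]-3-iodo-2,4-bis[2-(trimethylsilyl)ethoxy]pyridine 1-oxide | C[Si](C)(C)CCOc1c(I)c(OCC[Si](C)(C)C)c(c[n+]1[O-])[C@]2(O[Si](CC)(CC)CC)CC[C@@H](O[Si](C)(C)C(C)(C)C)CC2
F4 | step 4 | 3-(chloromagnesio) derivative of the N-oxide F3 | C[Si](C)(C)CCOc1c([Mg]Cl)c(OCC[Si](C)(C)C)c(c[n+]1[O-])[C@]2(O[Si](CC)(CC)CC)CC[C@@H](O[Si](C)(C)C(C)(C)C)CC2
F5 | step 2 | 8-{4,6-bis[2-(trimethylsilyl)ethoxy]pyridin-3-yl}-1,4-dioxaspiro[4.5]decan-8-ol | C[Si](C)(C)CCOc1cc(OCC[Si](C)(C)C)c(cn1)C2(O)CCC3(CC2)OCCO3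
F6 | step 2 | 4-{4,6-bis[2-(trimethylsilyl)ethoxy]pyridin-3-yl}-4-hydroxycyclohexan-1-one | C[Si](C)(C)CCOc1cc(OCC[Si](C)(C)C)c(cn1)C2(O)CCC(=O)CC2
F7 | step 2 | cis-1-{4,6-bis[2-(trimethylsilyl)ethoxy]pyridin-3-yl}cyclohexane-1,4-diol | C[Si](C)(C)CCOc1cc(OCC[Si](C)(C)C)c(cn1)[C@]2(O)CC[C@@H](O)CC2
F8 | step 2 | cis-1-{4,6-bis[2-(trimethylsilyl)ethoxy]pyridin-3-yl}-4-(tert-butyldimethylsilyloxy)cyclohexan-1-ol | C[Si](C)(C)CCOc1cc(OCC[Si](C)(C)C)c(cn1)[C@]2(O)CC[C@@H](O[Si](C)(C)C(C)(C)C)CC2
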